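The 19-membered ring is opened at the CH2–CH2 bond between para-phenylene ring B and catechol ring C. Both carbons are benzylic, so each is carried as an aryl aldehyde, and one McMurry coupling of dialdehyde 7 closes the macrocycle without any differentiation of the chain ends. Rings A and C are the same 5-aryloxy-3,4-dioxygenated unit, so phenol 1 serves twice. The ring B formyl group first activates fluoride for SNAr, then becomes a coupling partner. The precursor is the open chain B–O–A–CH=CH–D–O–C, whose Heck-derived E-stilbene is a rigid strut. One hydrogenation saturates both bridges and BBr3 frees the catechols.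

Key step: step 5

Ring labels: A is the catechol ring bonded through O to the para-phenylene ring B. C is the catechol ring bonded through O to the meta-phenylene ring D. The bridges are B–CH2CH2–C and D–CH2CH2–A. The target has no stereocentre.

Assumption: the alkene formed in step 5 is drawn Z, the geometry that closure against the E-strut should favour. Either geometry should be converted into 10 in step 6.

Step 1
Reactants: 1 3-hydroxy-4,5-dimethoxybenzaldehyde
Product: 2 5-ethenyl-2,3-dimethoxyphenol
Conditions: MePPh3Br (2.5 equiv), KOtBu (2.5 equiv), THF, 0 °C to rt; aq NH4Cl; used promptly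
Reagents that add atoms: methyltriphenylphosphonium bromide, C[P+](c1ccccc1)(c1ccccc1)c1ccccc1.[Br-]
Why: Wittig methylenation: the excess ylide first deprotonates the phenol, and because the phenoxide sits meta to the formyl group it cannot deactivate it by conjugation, so the aldehyde should be converted into the styrene as with simple 3-hydroxybenzaldehydes.

Step 2
Reactants: 2 5-ethenyl-2,3-dimethoxyphenol; 3 4-fluorobenzaldehyde
Product: 4 4-(5-ethenyl-2,3-dimethoxyphenoxy)benzaldehyde (rings A and B)
Conditions: K2CO3 (2 equiv), BHT (cat.), DMF, 110 °C
Reagents that add atoms: none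
Why: Nucleophilic aromatic substitution (SNAr): the para-formyl group stabilises the Meisenheimer adduct so that the phenoxide of 2 displaces fluoride, while the vinyl group is inert to carbonate and BHT holds back radical polymerisation.

Step 3
Reactants: 1 3-hydroxy-4,5-dimethoxybenzaldehyde; 5 3-bromophenylboronic acid
Product: 6 3-(3-bromophenoxy)-4,5-dimethoxybenzaldehyde (rings C and D)
Conditions: Cu(OAc)2 (2 equiv), pyridine (5 equiv), 4 Å MS, CH2Cl2, air, rt
Reagents that add atoms: none
Why: Chan–Lam coupling: transmetalation of the boronic acid to the copper phenoxide and C–O reductive elimination from trivalent copper form the diaryl ether at room temperature, conditions that accept ortho-alkoxy phenols and leave the aldehyde and the C–Br bond untouched.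

Step 4
Reactants: 4 4-(5-ethenyl-2,3-dimethoxyphenoxy)benzaldehyde; 6 3-(3-bromophenoxy)-4,5-dimethoxybenzaldehyde
Product: 7 3-[3-[(E)-2-[3-(4-formylphenoxy)-4,5-dimethoxyphenyl]ethenyl]phenoxy]-4,5-dimethoxybenzaldehyde (open chain B–O–A–CH=CH–D–O–C)
Conditions: Pd(OAc)2 (5 mol %), P(o-tol)3 (10 mol %), NaOAc (1.5 equiv), DMAc, 120 °C
Reagents that add atoms: none
Why: Mizoroki–Heck reaction: oxidative addition of zerovalent palladium into the only C–Br bond, insertion at the unsubstituted vinyl carbon and syn β-hydride elimination should give the E-stilbene, and both aldehydes, which have no α-hydrogen, tolerate the acetate base.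

Step 5
Reactants: 7 open-chain E-stilbene dialdehyde
Product: 9 macrocyclic diene (tetra-O-methyl ether of the target with an E double bond in the D–A bridge plus a Z double bond in the B–C bridge), via titanium pinacolate 8 (not isolated)
Conditions: TiCl4 (12 equiv), Zn dust (24 equiv), pyridine (6 equiv), THF, reflux 2 h; then 7 in THF by syringe pump over 20 h (final about 1 mM), reflux; aq K2CO3
Reagents that add atoms: none
Why: McMurry coupling: low-valent titanium made from TiCl4 and Zn gives one electron to each aryl aldehyde, the two ketyl radicals bound to the same titanium surface join to form the new C–C bond as pinacolate 8, and at reflux both C–O bonds break stepwise to leave the alkene and titanium oxide. The closest known reaction type is the intramolecular McMurry macrocyclisation of aromatic dialdehydes to stilbenophanes, a closure that is established for diaryl-ether cyclophanes of about this ring size. One lasting ring is closed, the 19-membered macrocycle, by end-to-end union of the formyl carbon on ring B and the formyl carbon on ring C of an open chain; the five-membered dioxatitanacycle of 8 is transient. The two carbinol stereocentres of 8 are uncontrolled and are erased by the deoxygenation, no stereocentre remains in 9, and the new alkene should be Z because the two ether oxygens and the three meta-phenylenes supply only five turns of about 60°, too few to close a ring that holds two E-alkenes. The selectivity needed is ring closure over intermolecular coupling, which is secured by syringe-pump addition that keeps 7 near millimolar, by anchoring of both carbonyl groups on the titanium surface and by the E-stilbene strut, which removes rotors from the chain. No chemoselectivity problem arises, since the two aldehydes are the only reducible groups and the aryl ethers and the stilbene are inert to the reagent.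

Step 6
Reactants: 9 macrocyclic diene
Product: 10 tetra-O-methyl ether of the target (both bridges saturated)
Conditions: H2 (1 atm), Pd/C (10 wt %), EtOAc–MeOH, rt
Reagents that add atoms: none
Why: Heterogeneous catalytic hydrogenation: both stilbene double bonds should be reduced on palladium whatever their geometry, which removes the E/Z question, while the aryl ethers are inert and no stereocentre is created.

Step 7
Reactants: 10 tetra-O-methyl ether of the target
Product: 12 target tetraphenol CNP0511668.0, via bis(bromodioxaborole) 11 (not isolated)
Conditions: BBr3 (8 equiv), CH2Cl2, −78 °C to rt, Ar; then H2O, 0 °C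
Reagents that add atoms: none
Why: Lewis-acid cleavage of aryl methyl ethers with BBr3: boron binds the methoxy oxygens, bromide attacks the methyl groups by SN2, each veratrole unit ends as the cyclic bromoborate of 11 that water hydrolyses, and the diaryl ether bonds, which offer no sp3 carbon for attack, survive.

Compound list
1 | 3-hydroxy-4,5-dimethoxybenzaldehyde | COc1cc(C=O)cc(O)c1OC | starting material
2 | 5-ethenyl-2,3-dimethoxyphenol | C=Cc1cc(O)c(OC)c(OC)c1 | intermediate
3 | 4-fluorobenzaldehyde | O=Cc1ccc(F)cc1 | starting material
4 | 4-(5-ethenyl-2,3-dimethoxyphenoxy)benzaldehyde | C=Cc1cc(OC)c(OC)c(Oc2ccc(C=O)cc2)c1 | intermediate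
5 | 3-bromophenylboronic acid | OB(O)c1cccc(Br)c1 | starting material
6 | 3-(3-bromophenoxy)-4,5-dimethoxybenzaldehyde | COc1cc(C=O)cc(Oc2cccc(Br)c2)c1OC | intermediate
7 | 3-[3-[(E)-2-[3-(4-formylphenoxy)-4,5-dimethoxyphenyl]ethenyl]phenoxy]-4,5-dimethoxybenzaldehyde | O=Cc1ccc(Oc2cc(/C=C/c3cccc(Oc4cc(C=O)cc(OC)c4OC)c3)cc(OC)c2OC)cc1 | intermediate
8 | macrocyclic titanium pinacolate (idealised dioxatitanacycle of divalent titanium; the two carbinol centres are unassigned and are destroyed in the same step) | O1c2ccc(cc2)C2O[Ti]OC2c2cc(OC)c(OC)c(c2)Oc2cccc(c2)/C=C/c2cc(OC)c(OC)c1c2 | intermediate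
9 | macrocyclic diene, E in the D–A bridge and Z in the B–C bridge, four OMe groups | O1c2ccc(cc2)/C=C\c2cc(OC)c(OC)c(c2)Oc2cccc(c2)/C=C/c2cc(OC)c(OC)c1c2 | intermediate
10 | tetra-O-methyl ether of the target | O1c2ccc(cc2)CCc2cc(OC)c(OC)c(c2)Oc2cccc(c2)CCc2cc(OC)c(OC)c1c2 | intermediate
11 | macrocycle with both catechols bound as 2-bromo-1,3,2-benzodioxaboroles | O1c2ccc(cc2)CCc2cc3OB(Br)Oc3c(c2)Oc2cccc(c2)CCc2cc3OB(Br)Oc3c1c2 | intermediate
12 | CNP0511668.0, macrocyclic bis(bibenzyl) tetraphenol | Oc1cc2cc(c1O)Oc1ccc(cc1)CCc1cc(O)c(O)c(c1)Oc1cccc(c1)CC2 | target

Total step count: 7. Longest linear sequence: 6 (steps 1, 2, 4, 5, 6, 7).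

Steps most likely to fail

Step 5. Intermolecular ketyl coupling to oligomers may outrun ring closure. The reaction may also stop at the pinacol stage, if the rigid E-strut holds the two formyl groups too far apart or makes the diene ring too strained. The fallback sets out from 7 and comes back at 10. It removes the strut first and closes the ring by reversible carbene metathesis instead of reductive coupling.
- Hydrogenation of 7 over Pd/C poisoned with Ph2S (H2, EtOAc, rt) should reduce only the alkene and leave the aromatic aldehydes, giving the saturated dialdehyde F1.
- Double Wittig methylenation (MePPh3Br, KOtBu, THF) should give the bis-styrene F2.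
- Ring-closing metathesis with the second-generation Hoveyda–Grubbs catalyst in dilute toluene at 80 °C, with an argon sparge, should give the macrocyclic mono-stilbene F3.
- Hydrogenation of F3 under the conditions of step 6 gives 10.

Step 4. Oxidative addition into the unactivated aryl bromide may be slow at a temperature where the electron-rich styrene polymerises or is arylated at its internal carbon. The fallback sets out from 4 and comes back at 7.
- Cross metathesis of 4 with vinylboronic acid pinacol ester (second-generation Grubbs catalyst, CH2Cl2, 40 °C) should give the (E)-styrylboronate F4.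
- Stereoretentive Suzuki–Miyaura coupling of F4 with 6 (Pd(PPh3)4, K2CO3, dioxane–water, 80 °C) fixes both the regiochemistry and the geometry of 7 at a lower temperature.

Step 3. Protodeboronation of 5 and oxidation of the phenol may compete with slow aryl transfer to the hindered ortho-methoxy phenoxide. The fallback sets out from 1 and comes back at 6. An Ullmann-type coupling of 1 with 1-bromo-3-iodobenzene (CuI, N,N-dimethylglycine, Cs2CO3, dioxane, 90 °C) should react only at the C–I bond and give 6 directly. No compound outside the list is made (F0).

Further compounds
F1 | step 5 | 3-[3-[2-[3-(4-formylphenoxy)-4,5-dimethoxyphenyl]ethyl]phenoxy]-4,5-dimethoxybenzaldehyde (saturated dialdehyde) | O=Cc1ccc(Oc2cc(CCc3cccc(Oc4cc(C=O)cc(OC)c4OC)c3)cc(OC)c2OC)cc1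
F2 | step 5 | bis-styrene from double methylenation of F1 | C=Cc1ccc(Oc2cc(CCc3cccc(Oc4cc(C=C)cc(OC)c4OC)c3)cc(OC)c2OC)cc1
F3 | step 5 | macrocyclic mono-stilbene, Z alkene in the B–C bridge, saturated D–A bridge, four OMe groups | O1c2ccc(cc2)/C=C\c2cc(OC)c(OC)c(c2)Oc2cccc(c2)CCc2cc(OC)c(OC)c1c2
F4 | step 4 | 4-[2,3-dimethoxy-5-[(E)-2-(4,4,5,5-tetramethyl-1,3,2-dioxaborolan-2-yl)ethenyl]phenoxy]benzaldehyde | CC1(C)OB(/C=C/c2cc(OC)c(OC)c(Oc3ccc(C=O)cc3)c2)OC1(C)C
F0 | step 3 | none | none
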